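Ring D, the dimethylpyran fused to ring B, is cut at C-4″–C-5′ and C-3″–C-2″ (flavanone numbering; ring D atoms carry double primes). The aryl ether unit C-5′=C-4′–O of ring B, once its oxygen carries an acetone-derived carbocation, is a cationic 2-oxadiene; ethyl vinyl ether, an acetylene equivalent, adds across its termini C-2″ and C-5′ in a formal oxa-Povarov [4+2] annulation and then loses ethanol. The precursor is just the isopropenyl ether of 4-bromoresorcinol; closure at the ring carbon para to the free hydroxyl gives the linear chromene. The bromide becomes a boronic acid, and a rhodium-catalysed asymmetric 1,4-addition to a 6,8-diprenylchromone then forges C-2–C-1′ and sets (2S).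

Key step: step 5

Assumptions: the descriptor at C-2 is read as (2S) (O-1 > C-1′ > C-3 > H); compounds 1, 2, 7, 8 and 10 are commercial; in diol 7 the hydroxyl para to bromine is taken to be the more reactive one in copper-mediated O-alkenylation.

Step 1
Reactants: 1 2,4,6-trihydroxyacetophenone; 2 prenyl bromide (2.2 equiv)
Product: 3 1-[2,4,6-trihydroxy-3,5-bis(3-methylbut-2-en-1-yl)phenyl]ethan-1-one
Conditions: KOH (10% aq), 0 °C → rt
Reagents that add atoms: none
Why: The phloroglucinol polyanion is an ambident nucleophile that is alkylated on carbon in water (phenolate C-prenylation, a Friedel–Crafts-type alkylation); the two free ring positions are the only ones available, and 3 should be separable from mono- and O-alkylated material.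

Step 2
Reactants: 3 1-[2,4,6-trihydroxy-3,5-bis(3-methylbut-2-en-1-yl)phenyl]ethan-1-one
Product: 4 1-[2-hydroxy-4,6-bis(methoxymethoxy)-3,5-bis(3-methylbut-2-en-1-yl)phenyl]ethan-1-one
Conditions: MOMCl (2.3 equiv), i-Pr2NEt, CH2Cl2, 0 °C → rt
Reagents that add atoms: chloromethyl methyl ether, COCCl
Why: Williamson-type O-alkylation (MOM protection) takes the para hydroxyl and one ortho hydroxyl, while the hydroxyl hydrogen-bonded to the acetyl carbonyl should be left free for the ring closure of step 3.

Step 3
Reactants: 4 1-[2-hydroxy-4,6-bis(methoxymethoxy)-3,5-bis(3-methylbut-2-en-1-yl)phenyl]ethan-1-one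
Product: 6 5,7-bis(methoxymethoxy)-6,8-bis(3-methylbut-2-en-1-yl)-4H-chromen-4-one, via enaminone 5 (not isolated)
Conditions: Me2NCH(OMe)2 (3 equiv), toluene, 90 °C; then AcOH (2 equiv), 60 °C
Reagents that add atoms: N,N-dimethylformamide dimethyl acetal, COC(OC)N(C)C
Why: Condensation of the methyl ketone with the amide acetal gives the enaminone, whose ortho phenol adds to the β-carbon and expels dimethylamine (enaminone route to chromones, 6-endo addition–elimination); acetic acid is too weak to cleave the MOM ethers.

Step 4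
Reactants: 7 4-bromobenzene-1,3-diol; 8 isopropenylboronic acid pinacol ester (1.0 equiv)
Product: 9 2-bromo-5-(prop-1-en-2-yloxy)phenol
Conditions: Cu(OAc)2 (0.2 equiv), pyridine (3 equiv), 4 Å molecular sieves, O2 (1 atm), CH2Cl2, rt
Reagents that add atoms: none
Why: Chan–Lam–Evans oxidative C–O coupling of a phenol with an alkenylboronate; the hydroxyl para to bromine should react first because it is less hindered and more electron-rich than the ortho-bromo hydroxyl, and the boronate is kept limiting to avoid double alkenylation.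

Step 5
Reactants: 9 2-bromo-5-(prop-1-en-2-yloxy)phenol; 10 ethyl vinyl ether (2.5 equiv)
Product: 13 6-bromo-2,2-dimethyl-2H-chromen-7-ol, via chloro ether 11 (not isolated), via ethoxychroman 12 (not isolated)
Conditions: HCl (1.0 equiv, 2 M in Et2O), CH2Cl2, −78 °C; ZnCl2 (0.2 equiv), then 10 added over 1 h, −78 → −30 °C; Et3N (1.5 equiv); then PPTS (10 mol %), toluene, 80 °C
Reagents that add atoms: none
Why: Proposed new method: HCl adds to the enol ether in the Markovnikov sense to give the tertiary α-chloro ether 11, which ZnCl2 ionises to the aryl oxocarbenium ion ArO+=CMe2; this adds to the CH2 terminus of 10 (C-2–C-3 bond, the same elementary step by which α-chloro ether/ZnCl2 pairs propagate vinyl ether polymerisation), and the resulting ethoxycarbenium ion is captured by the tethered arene (C-4–C-4a bond) to give 12, whose para-hydroxybenzylic ethoxy group then leaves as ethanol under PPTS (E1) to give the C-3=C-4 double bond. The closest known reaction type is the Povarov reaction in its oxa variant, the formal inverse-electron-demand [4+2] cycloaddition of aryl oxocarbenium ions (cationic 2-oxadienes) with alkenes to chromans; new here are the ketone-derived oxocarbenium ion and the enol ether used as an acetylene equivalent. The pyran ring closes by a 6-(enolendo)-exo-trig Friedel–Crafts alkylation. No stereocentre remains: C-4 of 12 is formed racemic and becomes sp2. Chemoselectivity (cross-addition instead of vinyl ether oligomerisation or intermolecular arylation) should be secured by pre-forming 11 so that no nucleophilic isopropenyl ether is left, by the much higher nucleophilicity of 10 than of the bromoarene, and by slow addition of 10 so that the intramolecular ring closure outruns a second addition. Regioselectivity (closure at the carbon para to the free hydroxyl, not at the carbon between the two oxygens) should be secured by the para-directing hydroxyl and by the steric demand of the gem-dimethyl-bearing tether at the flanked position.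

Step 6
Reactants: 13 6-bromo-2,2-dimethyl-2H-chromen-7-ol
Product: 14 6-bromo-7-(methoxymethoxy)-2,2-dimethyl-2H-chromene
Conditions: MOMCl (1.3 equiv), i-Pr2NEt, CH2Cl2, 0 °C → rt
Reagents that add atoms: chloromethyl methyl ether, COCCl
Why: Williamson-type O-alkylation of the phenol (MOM protection); the amine base keeps the medium non-acidic, so the acid-sensitive chromene should be untouched.

Step 7
Reactants: 14 6-bromo-7-(methoxymethoxy)-2,2-dimethyl-2H-chromene
Product: 16 [7-(methoxymethoxy)-2,2-dimethyl-2H-chromen-6-yl]boronic acid, via aryllithium 15 (not isolated)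
Conditions: n-BuLi (1.1 equiv), THF, −78 °C; B(Oi-Pr)3 (1.5 equiv), −78 °C → rt; AcOH, H2O
Reagents that add atoms: triisopropyl borate, CC(C)OB(OC(C)C)OC(C)C; water, O
Why: Bromine–lithium exchange at −78 °C (faster than any deprotonation and assisted by the ortho OMOM group), trapping with the borate and mild hydrolysis (lithiation–borylation); chromene and MOM ether should be inert to n-BuLi at this temperature.

Step 8
Reactants: 6 5,7-bis(methoxymethoxy)-6,8-bis(3-methylbut-2-en-1-yl)-4H-chromen-4-one; 16 [7-(methoxymethoxy)-2,2-dimethyl-2H-chromen-6-yl]boronic acid (2.5 equiv)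
Product: 17 (2S)-5,7-bis(methoxymethoxy)-2-[7-(methoxymethoxy)-2,2-dimethyl-2H-chromen-6-yl]-6,8-bis(3-methylbut-2-en-1-yl)-2,3-dihydro-4H-chromen-4-one
Conditions: [RhCl(C2H4)2]2 (2.5 mol %), (S)-2,2′-bis[bis(3,4,5-trifluorophenyl)phosphino]-6,6′-dimethoxy-1,1′-biphenyl (5.5 mol %), KOH (0.2 equiv, aq), toluene, 40 °C
Reagents that add atoms: none
Why: Rhodium-catalysed asymmetric 1,4-addition of an arylboronic acid to a chromone (Hayashi–Miyaura reaction): transmetalation gives an aryl complex of monovalent rhodium that inserts the C-2=C-3 bond and the resulting enolate is protonated by water; the C2-symmetric electron-poor bisphosphine decides the face, and the antipode that delivers the aryl group to the Re face of C-2 (giving 2S) is used, which by the model for cyclic enones should be the (S)-ligand and is to be confirmed on chromone itself.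

Step 9
Reactants: 17 (2S)-5,7-bis(methoxymethoxy)-2-[7-(methoxymethoxy)-2,2-dimethyl-2H-chromen-6-yl]-6,8-bis(3-methylbut-2-en-1-yl)-2,3-dihydro-4H-chromen-4-one
Product: 18 euchrenone a3, (2S)-5,7-dihydroxy-2-(7-hydroxy-2,2-dimethyl-2H-chromen-6-yl)-6,8-bis(3-methylbut-2-en-1-yl)-2,3-dihydro-4H-chromen-4-one
Conditions: 3 M HCl (aq)/MeOH (1:4), 45 °C
Reagents that add atoms: none
Why: Acid-catalysed acetal exchange (MOM cleavage to dimethoxymethane) frees the three phenols; under these mild protic conditions the prenyl groups and chromene should survive, and C-2 is not touched because no base is present to open the chromanone by retro-oxa-Michael reaction.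

Compound list
1 | 2,4,6-trihydroxyacetophenone | CC(=O)c1c(O)cc(O)cc1O | starting material
2 | prenyl bromide (1-bromo-3-methylbut-2-ene) | CC(C)=CCBr | starting material
3 | 1-[2,4,6-trihydroxy-3,5-bis(3-methylbut-2-en-1-yl)phenyl]ethan-1-one | CC(=O)c1c(O)c(CC=C(C)C)c(O)c(CC=C(C)C)c1O | intermediate
4 | 1-[2-hydroxy-4,6-bis(methoxymethoxy)-3,5-bis(3-methylbut-2-en-1-yl)phenyl]ethan-1-one | CC(=O)c1c(O)c(CC=C(C)C)c(OCOC)c(CC=C(C)C)c1OCOC | intermediate
5 | (E)-3-(dimethylamino)-1-[2-hydroxy-4,6-bis(methoxymethoxy)-3,5-bis(3-methylbut-2-en-1-yl)phenyl]prop-2-en-1-one (not isolated) | CN(C)/C=C/C(=O)c1c(O)c(CC=C(C)C)c(OCOC)c(CC=C(C)C)c1OCOC | intermediate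
6 | 5,7-bis(methoxymethoxy)-6,8-bis(3-methylbut-2-en-1-yl)-4H-chromen-4-one | O=c1ccoc2c1c(OCOC)c(CC=C(C)C)c(OCOC)c2CC=C(C)C | intermediate
7 | 4-bromobenzene-1,3-diol (4-bromoresorcinol) | Oc1ccc(Br)c(O)c1 | starting material
8 | isopropenylboronic acid pinacol ester | CC(=C)B1OC(C)(C)C(C)(C)O1 | starting material
9 | 2-bromo-5-(prop-1-en-2-yloxy)phenol | C=C(C)Oc1ccc(Br)c(O)c1 | intermediate
10 | ethyl vinyl ether | C=COCC | starting material
11 | 2-bromo-5-[(2-chloropropan-2-yl)oxy]phenol (not isolated) | CC(C)(Cl)Oc1ccc(Br)c(O)c1 | intermediate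
12 | 6-bromo-4-ethoxy-2,2-dimethyl-3,4-dihydro-2H-chromen-7-ol, racemic (not isolated) | CCOC1CC(C)(C)Oc2cc(O)c(Br)cc21 | intermediate
13 | 6-bromo-2,2-dimethyl-2H-chromen-7-ol | CC1(C)C=Cc2cc(Br)c(O)cc2O1 | intermediate
14 | 6-bromo-7-(methoxymethoxy)-2,2-dimethyl-2H-chromene | COCOc1cc2c(cc1Br)C=CC(C)(C)O2 | intermediate
15 | [7-(methoxymethoxy)-2,2-dimethyl-2H-chromen-6-yl]lithium (not isolated) | [Li]c1cc2c(cc1OCOC)OC(C)(C)C=C2 | intermediate
16 | [7-(methoxymethoxy)-2,2-dimethyl-2H-chromen-6-yl]boronic acid | OB(O)c1cc2c(cc1OCOC)OC(C)(C)C=C2 | intermediate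
17 | (2S)-5,7-bis(methoxymethoxy)-2-[7-(methoxymethoxy)-2,2-dimethyl-2H-chromen-6-yl]-6,8-bis(3-methylbut-2-en-1-yl)-2,3-dihydro-4H-chromen-4-one | CC(C)=CCc1c(OCOC)c(CC=C(C)C)c2c(c1OCOC)C(=O)C[C@@H](c1cc3c(cc1OCOC)OC(C)(C)C=C3)O2 | intermediate
18 | euchrenone a3 | CC(C)=CCc1c(O)c(CC=C(C)C)c2c(c1O)C(=O)C[C@@H](c1cc3c(cc1O)OC(C)(C)C=C3)O2 | target

Total step count: 9. Longest linear sequence: 6 steps (steps 4 to 9, from 7 to 18); the ring A branch (steps 1 to 3) joins at step 8.

Steps most likely to fail

Step 5 (proposed new method). The vinyl ether may oligomerise faster than the ring closes, the oxocarbenium ion may alkylate a second arene or the free phenol, closure may occur at the carbon between the two oxygens, and the electron-rich chromene may dimerise under acid during ethanol loss. The fallback uses known chemistry, sets out from compound 7 and comes back at compound 13. Compound 7 is O-alkylated at the less hindered hydroxyl with 3-chloro-3-methylbut-1-yne (K2CO3, KI, acetone, reflux) to give 2-bromo-5-[(2-methylbut-3-yn-2-yl)oxy]phenol F1. Heating F1 in N,N-diethylaniline at 190 °C should give 13 by aryl propargyl ether Claisen rearrangement, [1,5]-hydrogen shift and oxa-6π electrocyclisation, with closure para to the hydroxyl expected to dominate.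

Step 8. Protodeboronation of the ortho-alkoxy, electron-rich boronic acid may outpace a slow insertion into the electron-rich chromone, the product may ring-open under base (retro-oxa-Michael) with loss of enantiopurity, and facial selectivity may be insufficient. The fallback sets out from compounds 14 and 4 and comes back at compound 17. Compound 14 is lithiated (n-BuLi, THF, −78 °C) and formylated with DMF to give 7-(methoxymethoxy)-2,2-dimethyl-2H-chromene-6-carbaldehyde F2. Claisen–Schmidt condensation of F2 with 4 (KOH, EtOH, rt) should give (E)-1-[2-hydroxy-4,6-bis(methoxymethoxy)-3,5-bis(3-methylbut-2-en-1-yl)phenyl]-3-[7-(methoxymethoxy)-2,2-dimethyl-2H-chromen-6-yl]prop-2-en-1-one F3. Oxa-Michael cyclisation (NaOAc, EtOH, reflux) should give racemic 5,7-bis(methoxymethoxy)-2-[7-(methoxymethoxy)-2,2-dimethyl-2H-chromen-6-yl]-6,8-bis(3-methylbut-2-en-1-yl)-2,3-dihydro-4H-chromen-4-one F4, which is resolved by preparative chromatography on a chiral stationary phase to give 17.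

Step 4. The copper-mediated coupling may not discriminate between the two hydroxyl groups, or may alkenylate both. The fallback leaves the route at compound 7, which it replaces by the commercial, regiodefined 4-bromo-3-methoxyphenol F5, and comes back at compound 13. Coupling of F5 with 8 under the conditions of step 4 (only one hydroxyl is present) gives 1-bromo-2-methoxy-4-(prop-1-en-2-yloxy)benzene F6. Annulation of F6 with 10 under the conditions of step 5 should proceed through 1-bromo-4-[(2-chloropropan-2-yl)oxy]-2-methoxybenzene F7 and 6-bromo-4-ethoxy-7-methoxy-2,2-dimethyl-3,4-dihydro-2H-chromene F8 (neither isolated) to 6-bromo-7-methoxy-2,2-dimethyl-2H-chromene F9. O-Demethylation of F9 with NaSEt (DMF, 130 °C) returns 13.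

Further compounds
F1 | step 5 | 2-bromo-5-[(2-methylbut-3-yn-2-yl)oxy]phenol | C#CC(C)(C)Oc1ccc(Br)c(O)c1
F2 | step 8 | 7-(methoxymethoxy)-2,2-dimethyl-2H-chromene-6-carbaldehyde | COCOc1cc2c(cc1C=O)C=CC(C)(C)O2
F3 | step 8 | (E)-1-[2-hydroxy-4,6-bis(methoxymethoxy)-3,5-bis(3-methylbut-2-en-1-yl)phenyl]-3-[7-(methoxymethoxy)-2,2-dimethyl-2H-chromen-6-yl]prop-2-en-1-one | COCOc1cc2c(cc1/C=C/C(=O)c1c(O)c(CC=C(C)C)c(OCOC)c(CC=C(C)C)c1OCOC)C=CC(C)(C)O2
F4 | step 8 | racemic 5,7-bis(methoxymethoxy)-2-[7-(methoxymethoxy)-2,2-dimethyl-2H-chromen-6-yl]-6,8-bis(3-methylbut-2-en-1-yl)-2,3-dihydro-4H-chromen-4-one | CC(C)=CCc1c(OCOC)c(CC=C(C)C)c2c(c1OCOC)C(=O)CC(c1cc3c(cc1OCOC)OC(C)(C)C=C3)O2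
F5 | step 4 | 4-bromo-3-methoxyphenol | COc1cc(O)ccc1Br
F6 | step 4 | 1-bromo-2-methoxy-4-(prop-1-en-2-yloxy)benzene | C=C(C)Oc1ccc(Br)c(OC)c1
F7 | step 4 | 1-bromo-4-[(2-chloropropan-2-yl)oxy]-2-methoxybenzene | COc1cc(OC(C)(C)Cl)ccc1Br
F8 | step 4 | 6-bromo-4-ethoxy-7-methoxy-2,2-dimethyl-3,4-dihydro-2H-chromene, racemic | CCOC1CC(C)(C)Oc2cc(OC)c(Br)cc21
F9 | step 4 | 6-bromo-7-methoxy-2,2-dimethyl-2H-chromene | COc1cc2c(cc1Br)C=CC(C)(C)O2
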